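**Plan**

- Retros: remove the C5 acetate, cut the aryl ether bond O–C7 (umbelliferone plus a primary alcohol), then cut ring bond C1–C2 by a retro-Wolff ring expansion.
- Enabling feature: ring carbon C1 carries the exocyclic oxidised carbon C7 (the ArOCH2 carbon) directly beside the methyl-bearing alkene carbon C2. The cyclohexene C1–C6 (C3 alkene CH, C4 CH2, C5 acetoxy CH, C6 CMe2) is therefore the contraction product of a 2,6,6-trimethylcyclohept-2-enone whose carbonyl carbon ends up as C7.
- Forward: carvone is isomerised to the seven-membered dienone eucarvone, which already holds C2-Me, C2=C3 and the CMe2 carbon in order. Epoxidation and reductive opening place oxygen on C5, diazo transfer activates the α' carbon, and photolysis contracts the seven-membered ring to the six-membered ring ester.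
- The ester is reduced, joined to umbelliferone by Mitsunobu etherification, desilylated and acetylated.
- Stereochemistry: C5 comes from catalyst-controlled Jacobsen epoxidation of the distal cis alkene; C1 comes from base equilibration of the ester to the trans (1R,5R) epimer, governed by C5.

Key step: step 8

Numbering remark: target numbering as above. Seven-membered intermediates are numbered as cycloheptenones (C1 = carbonyl carbon); their C7 becomes target C1, their carbonyl carbon becomes target C7, and C2–C6 keep their numbers.

Assumption: (R,R)-(salen)MnCl is taken to deliver oxygen to the 4,5-alkene of eucarvone with the facial sense it shows for 2,2-dimethylchromene (vinyl in the role of aryl). Should the sense prove opposite, the (S,S) complex is used. Either enantiomer of carvone serves, since its stereocentre is erased in step 2.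

**Route**

Step 1
Reactants: 1 (R)-carvone
Product: 2 (5R)-5-(2-bromopropan-2-yl)-2-methylcyclohex-2-en-1-one (carvone hydrobromide)
Conditions: HBr (33% in AcOH), 0–10 °C
Reagents that add atoms: hydrogen bromide, Br
Why: Markovnikov ionic hydrobromination, in which the isolated 1,1-disubstituted isopropenyl alkene is protonated to a tertiary cation and captured by bromide while the electron-poor enone alkene is left alone.

Step 2
Reactants: 2 carvone hydrobromide
Product: 4 eucarvone (2,6,6-trimethylcyclohepta-2,4-dien-1-one), via carenone 3 (not isolated)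
Conditions: KOH, MeOH, 0 °C then reflux
Reagents that add atoms: none
Why: Classical eucarvone synthesis, in which the α'-enolate displaces the tertiary bromide intramolecularly (1,3-elimination) to give the cis-fused cyclopropane 3, whose dienolate opens by a norcaradiene-to-cycloheptatriene type electrocyclic ring expansion and is reprotonated to the conjugated, achiral dienone.

Step 3
Reactants: 4 eucarvone
Product: 5 (4R,5S)-4,5-epoxy-2,6,6-trimethylcyclohept-2-en-1-one
Conditions: (R,R)-(salen)MnCl [salen = N,N'-bis(3,5-di-tert-butylsalicylidene)cyclohexane-1,2-diaminate] (5 mol %), 4-phenylpyridine N-oxide (20 mol %), aq NaOCl (pH 11.3), CH2Cl2, 0 °C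
Reagents that add atoms: sodium hypochlorite, [Na+].[O-]Cl
Why: Jacobsen epoxidation, in which the electrophilic manganese oxo species should attack the more electron-rich distal cis alkene C4=C5 (conjugated on one side, flanked by a quaternary carbon on the other, as in 2,2-dimethylchromene) rather than the enone alkene, and side-on approach over the chiral diamine backbone sets both epoxide carbons and hence C5 by catalyst control.

Step 4
Reactants: 5 (4R,5S)-4,5-epoxy-2,6,6-trimethylcyclohept-2-en-1-one
Product: 6 (5R)-5-hydroxy-2,6,6-trimethylcyclohept-3-en-1-one as C2 epimers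
Conditions: SmI2 (2.2 equiv), THF–MeOH, −78 °C
Reagents that add atoms: none
Why: Single-electron reductive opening of a vinylogous α,β-epoxy ketone with samarium diiodide, in which two electrons enter the dienone, the allylic C4–O bond breaks to a samarium dienolate that methanol protonates kinetically at C2, and the C5–O bond with its configuration is untouched.

Step 5
Reactants: 6 (5R)-5-hydroxy-2,6,6-trimethylcyclohept-3-en-1-one
Product: 7 (5R)-5-hydroxy-2,6,6-trimethylcyclohept-2-en-1-one
Conditions: DBU (0.2 equiv), CH2Cl2, rt
Reagents that add atoms: none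
Why: Base-mediated isomerisation of a β,γ- to an α,β-unsaturated ketone through the dienolate, reprotonation at C4 giving the conjugated trisubstituted enone that should be preferred at equilibrium, while hydroxide is too poor a leaving group for vinylogous elimination under these mild conditions.

Step 6
Reactants: 7 (5R)-5-hydroxy-2,6,6-trimethylcyclohept-2-en-1-one
Product: 8 (5R)-5-(tert-butyldimethylsilyloxy)-2,6,6-trimethylcyclohept-2-en-1-one
Conditions: TBSOTf, 2,6-lutidine, CH2Cl2, −78 to 0 °C
Reagents that add atoms: tert-butyldimethylsilyl trifluoromethanesulfonate, CC(C)(C)[Si](C)(C)OS(=O)(=O)C(F)(F)F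
Why: Silyl ether formation with the triflate, which is reactive enough for a secondary alcohol next to a quaternary carbon (any bridged hemiketal form of 7 drains through the open hydroxy ketone), giving an ether that tolerates the enolate, photochemical, methoxide and hydride steps ahead.

Step 7
Reactants: 8 (5R)-5-(tert-butyldimethylsilyloxy)-2,6,6-trimethylcyclohept-2-en-1-one
Product: 10 (5R)-7-diazo-5-(tert-butyldimethylsilyloxy)-2,6,6-trimethylcyclohept-2-en-1-one, via trifluoroacetyl ketone 9 (not isolated)
Conditions: LiN(SiMe3)2, THF, −78 °C; CF3CO2CH2CF3; aq HCl work-up, crude 9; then MsN3, Et3N, H2O (1 equiv), MeCN, rt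
Reagents that add atoms: methanesulfonyl azide, CS(=O)(=O)N=[N+]=[N-] (the two diazo nitrogens); 2,2,2-trifluoroethyl trifluoroacetate, O=C(OCC(F)(F)F)C(F)(F)F (the trifluoroacetyl group of 9 only, lost again)
Why: Detrifluoroacetylative (Regitz-type deacylative) diazo transfer, in which kinetic deprotonation of the enone at the α' carbon C7 (cross-conjugated enolate) and Claisen acylation activate C7, and the 1,3-dicarbonyl anion then adds to the sulfonyl azide and fragments with loss of the trifluoroacetyl group as the acylsulfonamide.

Step 8
Reactants: 10 (5R)-7-diazo-5-(tert-butyldimethylsilyloxy)-2,6,6-trimethylcyclohept-2-en-1-one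
Product: 12 methyl (5R)-5-(tert-butyldimethylsilyloxy)-2,6,6-trimethylcyclohex-2-ene-1-carboxylate as C1 epimers, via vinylketene 11 (not isolated)
Conditions: hν (300 nm, Pyrex), degassed MeOH, 0 °C
Reagents that add atoms: methanol, CO
Why: Photochemical Wolff rearrangement: excitation of the diazo ketone, held s-cis by the ring, expels N2 and the alkenyl carbon C2 shifts from the carbonyl carbon to the former diazo carbon (concerted or through the singlet acylcarbene), which creates the C1–C2 bond of the target and the vinylketene 11 that methanol captures as the ester. The closest known reactions are the Wolff ring contraction of cyclic 2-diazo ketones and the photolysis of α'-diazo enones to vinylketenes. The six-membered ring is formed not by cyclisation but by contraction of the seven-membered ring through this 1,2-shift, the carbonyl carbon leaving the ring to become C7. The new stereocentre C1 arises when the ketene hemiacetal (a dienol) is protonated and is not controlled here; it is brought under thermodynamic control in step 9, and C5 is a spectator. The step needs migration instead of other carbene reactions and α- instead of γ-protonation: C2 is the only group on the carbonyl carbon that can migrate, the other neighbour of the diazo carbon is the quaternary C6 so that no 1,2-hydride shift is possible, and dienols are protonated kinetically at the α carbon, which keeps the C2=C3 alkene in place.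

Step 9
Reactants: 12 methyl (5R)-5-(tert-butyldimethylsilyloxy)-2,6,6-trimethylcyclohex-2-ene-1-carboxylate as C1 epimers
Product: 13 methyl (1R,5R)-5-(tert-butyldimethylsilyloxy)-2,6,6-trimethylcyclohex-2-ene-1-carboxylate (trans)
Conditions: NaOMe (0.3 equiv), MeOH, 40 °C
Reagents that add atoms: none
Why: Thermodynamic epimerisation of the doubly activated (allylic and α to the ester) C1–H through the ester enolate, the trans epimer being the only one that can hold the ester pseudoaxial (no allylic 1,2-strain with the C2 methyl) and the silyloxy group equatorial at the same time, so that equilibration should funnel the mixture to the (1R,5R) ester.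

Step 10
Reactants: 13 methyl (1R,5R)-5-(tert-butyldimethylsilyloxy)-2,6,6-trimethylcyclohex-2-ene-1-carboxylate
Product: 14 [(1R,5R)-5-(tert-butyldimethylsilyloxy)-2,6,6-trimethylcyclohex-2-en-1-yl]methanol
Conditions: LiAlH4, THF, 0 °C; aq NaOH work-up
Reagents that add atoms: none
Why: Hydride reduction of an ester to the primary alcohol, fast enough at 0 °C that C1 is not epimerised on the way and after which C1 is no longer acidic, with silyl ether and alkene inert.

Step 11
Reactants: 14 [(1R,5R)-5-(tert-butyldimethylsilyloxy)-2,6,6-trimethylcyclohex-2-en-1-yl]methanol; 15 umbelliferone (7-hydroxy-2H-chromen-2-one)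
Product: 16 7-{[(1R,5R)-5-(tert-butyldimethylsilyloxy)-2,6,6-trimethylcyclohex-2-en-1-yl]methoxy}-2H-chromen-2-one
Conditions: PPh3, DIAD, THF, 0 °C to rt
Reagents that add atoms: none
Why: Mitsunobu etherification, in which the primary alcohol is activated as the alkoxyphosphonium ion and displaced at the CH2 carbon C7 by the acidic phenol of umbelliferone (pKa about 8), so that no stereocentre is involved and the coumarin lactone sees only neutral conditions.

Step 12
Reactants: 16 7-{[(1R,5R)-5-(tert-butyldimethylsilyloxy)-2,6,6-trimethylcyclohex-2-en-1-yl]methoxy}-2H-chromen-2-one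
Product: 17 7-{[(1R,5R)-5-hydroxy-2,6,6-trimethylcyclohex-2-en-1-yl]methoxy}-2H-chromen-2-one
Conditions: HF·pyridine, pyridine, THF, 0 °C to rt
Reagents that add atoms: none
Why: Fluoride-driven cleavage of the silyl ether at the Si–O bond, so that C5 keeps its configuration, under buffered non-basic conditions that should spare the coumarin lactone, the aryl ether and the trisubstituted alkene.

Step 13
Reactants: 17 7-{[(1R,5R)-5-hydroxy-2,6,6-trimethylcyclohex-2-en-1-yl]methoxy}-2H-chromen-2-one
Product: 18 7-{[(1R,5R)-5-acetoxy-2,6,6-trimethylcyclohex-2-en-1-yl]methoxy}-2H-chromen-2-one (target)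
Conditions: Ac2O, DMAP (cat.), pyridine, CH2Cl2, rt
Reagents that add atoms: acetic anhydride, CC(=O)OC(C)=O
Why: DMAP-catalysed acylation of the hindered secondary alcohol through the N-acetylpyridinium ion, which reacts at the O–H bond and therefore leaves the C5 configuration unchanged.

**Compound list**

1 | (R)-carvone | CC(=C)[C@@H]1CC=C(C)C(=O)C1 | starting material
2 | (5R)-5-(2-bromopropan-2-yl)-2-methylcyclohex-2-en-1-one (carvone hydrobromide) | CC(C)(Br)[C@@H]1CC=C(C)C(=O)C1 | intermediate
3 | carenone, cis-fused (1S,6R)-3,7,7-trimethylbicyclo[4.1.0]hept-3-en-2-one | CC1=CC[C@@H]2[C@H](C1=O)C2(C)C | intermediate (not isolated)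
4 | eucarvone, 2,6,6-trimethylcyclohepta-2,4-dien-1-one (achiral) | CC1=CC=CC(C)(C)CC1=O | intermediate
5 | (4R,5S)-4,5-epoxy-2,6,6-trimethylcyclohept-2-en-1-one | CC1=C[C@H]2O[C@H]2C(C)(C)CC1=O | intermediate
6 | (5R)-5-hydroxy-2,6,6-trimethylcyclohept-3-en-1-one, C2 epimers | O[C@@H]1C=CC(C)C(=O)CC1(C)C | intermediate
7 | (5R)-5-hydroxy-2,6,6-trimethylcyclohept-2-en-1-one | O[C@@H]1CC=C(C)C(=O)CC1(C)C | intermediate
8 | (5R)-5-(tert-butyldimethylsilyloxy)-2,6,6-trimethylcyclohept-2-en-1-one | CC(C)(C)[Si](C)(C)O[C@@H]1CC=C(C)C(=O)CC1(C)C | intermediate
9 | (5R)-5-(tert-butyldimethylsilyloxy)-2,6,6-trimethyl-7-(trifluoroacetyl)cyclohept-2-en-1-one, C7 epimers or enol | CC(C)(C)[Si](C)(C)O[C@@H]1CC=C(C)C(=O)C(C(=O)C(F)(F)F)C1(C)C | intermediate (not isolated)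
10 | (5R)-7-diazo-5-(tert-butyldimethylsilyloxy)-2,6,6-trimethylcyclohept-2-en-1-one | CC(C)(C)[Si](C)(C)O[C@@H]1CC=C(C)C(=O)C(=[N+]=[N-])C1(C)C | intermediate
11 | vinylketene, [(5R)-5-(tert-butyldimethylsilyloxy)-2,6,6-trimethylcyclohex-2-en-1-ylidene]methanone | CC(C)(C)[Si](C)(C)O[C@@H]1CC=C(C)C(=C=O)C1(C)C | intermediate (not isolated)
12 | methyl (5R)-5-(tert-butyldimethylsilyloxy)-2,6,6-trimethylcyclohex-2-ene-1-carboxylate, C1 epimers | CC(C)(C)[Si](C)(C)O[C@@H]1CC=C(C)C(C(=O)OC)C1(C)C | intermediate
13 | methyl (1R,5R)-5-(tert-butyldimethylsilyloxy)-2,6,6-trimethylcyclohex-2-ene-1-carboxylate (trans) | CC(C)(C)[Si](C)(C)O[C@@H]1CC=C(C)[C@@H](C(=O)OC)C1(C)C | intermediate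
14 | [(1R,5R)-5-(tert-butyldimethylsilyloxy)-2,6,6-trimethylcyclohex-2-en-1-yl]methanol | CC(C)(C)[Si](C)(C)O[C@@H]1CC=C(C)[C@@H](CO)C1(C)C | intermediate
15 | umbelliferone (7-hydroxy-2H-chromen-2-one) | Oc1ccc2ccc(=O)oc2c1 | starting material
16 | 7-{[(1R,5R)-5-(tert-butyldimethylsilyloxy)-2,6,6-trimethylcyclohex-2-en-1-yl]methoxy}-2H-chromen-2-one | CC(C)(C)[Si](C)(C)O[C@@H]1CC=C(C)[C@@H](COc2ccc3ccc(=O)oc3c2)C1(C)C | intermediate
17 | 7-{[(1R,5R)-5-hydroxy-2,6,6-trimethylcyclohex-2-en-1-yl]methoxy}-2H-chromen-2-one | O[C@@H]1CC=C(C)[C@@H](COc2ccc3ccc(=O)oc3c2)C1(C)C | intermediate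
18 | 7-{[(1R,5R)-5-acetoxy-2,6,6-trimethylcyclohex-2-en-1-yl]methoxy}-2H-chromen-2-one | CC(=O)O[C@@H]1CC=C(C)[C@@H](COc2ccc3ccc(=O)oc3c2)C1(C)C | target

**Summary and risks**

Total step count: 13. Longest linear sequence: 13 steps, from 1 to 18; umbelliferone 15 enters at step 11.

Steps most likely to fail:

1. Step 3. Oxygen transfer may occur with poor facial discrimination on this dienone, whose vinylogous carbonyl group makes the alkene less electron-rich than a chromene. Uncatalysed epoxidation by hypochlorite may also erode the enantiomeric purity. Fallback (resolution instead of asymmetric catalysis), setting out from 4 and returning at 7: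
   - Epoxidation of 4 with mCPBA and NaHCO3 in CH2Cl2 gives racemic 4,5-epoxy-2,6,6-trimethylcyclohept-2-en-1-one F1.
   - The conditions of steps 4 and 5 take this through racemic 5-hydroxy-2,6,6-trimethylcyclohept-3-en-1-one F2 to racemic 5-hydroxy-2,6,6-trimethylcyclohept-2-en-1-one F3.
   - Lipase-catalysed transesterification (Burkholderia cepacia lipase, vinyl acetate, MTBE) should acetylate the R alcohol, in line with the usual preference of lipases for secondary alcohols with one large and one medium substituent. It would give (5R)-5-acetoxy-2,6,6-trimethylcyclohept-2-en-1-one F4 and leave the S alcohol, which is removed by chromatography.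
   - Hydrolysis of F4 with the same lipase in pH 7 phosphate buffer gives 7. Neutral conditions are chosen to avoid vinylogous elimination of acetate.

2. Step 9. The equilibrium may not lie far enough on the trans side, or methoxide may move the C2=C3 alkene into conjugation with the ester. Fallback (separation through selective lactonisation instead of equilibration), setting out from 12 and returning at 13:
   - The kinetic mixture 12 is desilylated with HF·pyridine in THF and then stirred with catalytic PPTS in CH2Cl2.
   - The cis-hydroxy ester closes to the bridged lactone (1S,5R)-2,8,8-trimethyl-6-oxabicyclo[3.2.1]oct-2-en-7-one F6. The trans epimer, methyl (1R,5R)-5-hydroxy-2,6,6-trimethylcyclohex-2-ene-1-carboxylate F5, cannot lactonise and is separated by chromatography.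
   - Silylation of F5 with TBSOTf and 2,6-lutidine gives 13. The cis material is sacrificed.

3. Step 8. The excited diazo ketone may follow carbene pathways (insertion into a C–H bond of a C6 methyl, 1,2-methyl shift) or secondary photochemistry instead of alkenyl migration. The dienol may also be protonated at the γ carbon, giving the conjugated ester. Fallback (ionic ring contraction without a diazo compound or light), setting out from 8 and returning at 12:
   - The lithium enolate of 8 (LiN(SiMe3)2, THF, −78 °C) is brominated with NBS to (5R)-7-bromo-5-(tert-butyldimethylsilyloxy)-2,6,6-trimethylcyclohept-2-en-1-one F7.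
   - NaOMe in MeOH at 0 °C should then bring about a quasi-Favorskii (semibenzilic) rearrangement: methoxide adds to the carbonyl group and the alkenyl carbon C2 shifts to C7 as bromide leaves.
   - The same C–C bond is formed, and the product is the ester 12 as C1 epimers. The quaternary C6 excludes competing elimination of HBr.

Further compounds
F1 | step 3 | racemic 4,5-epoxy-2,6,6-trimethylcyclohept-2-en-1-one (cis-fused) | CC1=CC2OC2C(C)(C)CC1=O
F2 | step 3 | racemic 5-hydroxy-2,6,6-trimethylcyclohept-3-en-1-one, C2 epimers | OC1C=CC(C)C(=O)CC1(C)C
F3 | step 3 | racemic 5-hydroxy-2,6,6-trimethylcyclohept-2-en-1-one | OC1CC=C(C)C(=O)CC1(C)C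
F4 | step 3 | (5R)-5-acetoxy-2,6,6-trimethylcyclohept-2-en-1-one | CC(=O)O[C@@H]1CC=C(C)C(=O)CC1(C)C
F5 | step 9 | methyl (1R,5R)-5-hydroxy-2,6,6-trimethylcyclohex-2-ene-1-carboxylate | O[C@@H]1CC=C(C)[C@@H](C(=O)OC)C1(C)C
F6 | step 9 | (1S,5R)-2,8,8-trimethyl-6-oxabicyclo[3.2.1]oct-2-en-7-one | CC1=CC[C@H]2OC(=O)[C@@H]1C2(C)C
F7 | step 8 | (5R)-7-bromo-5-(tert-butyldimethylsilyloxy)-2,6,6-trimethylcyclohept-2-en-1-one, C7 epimers | CC(C)(C)[Si](C)(C)O[C@@H]1CC=C(C)C(=O)C(Br)C1(C)C
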